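**Retrosynthetic overview** (piperidine numbering: N1, C2 methyl, C3 acetoxy, C6 side chain)
- The target comes from (−)-spectaline by O-acetylation, and spectaline from a 3-hydroxy-2-methyl-2,3,4,5-tetrahydropyridine by cis-selective hydrogenation, which sets C6.
- The ring is cut into two three-atom pieces, N1–C2–C3 and C4–C5–C6. The C3–C4 bond and the N1–C6 bond are made in one flask from a D-alanine ester (C3 at the ester oxidation level, nitrogen as a chelating benzophenone imine) and a β-ketal Grignard reagent, a ketone homoenolate that carries the whole side chain.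
- Enabling feature: the oxygen-bearing C3 and the nitrogen-bearing C6 are 1,4-related across the unfunctionalised C4–C5 unit, and C2(N)–C3(O) is a syn vicinal amino alcohol whose C2 and methyl group are D-alanine. Joining carbonyl-derived C3 to C4 (β to the C6 carbonyl, so of like polarity) needs a polarity-reversed C4–C5–C6 unit; N1 then stands 1,5 to the C6 carbonyl and the ring closes by itself as a cyclic imine.
- Side chain: Grignard acylation with 3-bromopropanoyl chloride, cross-metathesis with hex-5-en-2-one, bis-ketalisation. The piperidine is the only ring formed (step 5).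

Key step: step 5

Assumption: the cross-metathesis in step 2 is taken to give mainly the E alkene; all compounds carrying this double bond are drawn as E, and any Z isomer converges at 15.

**Step 1**
Reactants: 1 10-bromodec-1-ene; 2 3-bromopropanoyl chloride
Product: 4 1-bromotridec-12-en-3-one, via dec-9-enylmagnesium bromide 3 (not isolated)
Conditions: 1, Mg, THF, rt; then added to 2, Fe(acac)3 (3 mol %), THF, −78 °C; aq NH4Cl
Reagents that add atoms: none
Why: Iron-catalysed acylation of an alkyl Grignard reagent with an acid chloride is much faster at −78 °C than attack on the primary bromide or on the ketone formed, so the β-bromo ketone should result; no stereocenter is formed.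

**Step 2**
Reactants: 4 1-bromotridec-12-en-3-one; 5 hex-5-en-2-one
Product: 6 (5E)-17-bromoheptadec-5-ene-2,15-dione
Conditions: 5 (4 equiv), second-generation Hoveyda–Grubbs catalyst (H2IMes)Cl2Ru(=CH–C6H4–2-OiPr) (3 mol %), CH2Cl2, 40 °C
Reagents that add atoms: none
Why: Olefin cross-metathesis of two terminal alkenes is driven by loss of ethene and by the excess of the cheap ketone partner; the phosphine-free catalyst should leave the β-bromo ketone untouched, and the alkene geometry is irrelevant because the double bond is hydrogenated in step 6.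

**Step 3**
Reactants: 6 (5E)-17-bromoheptadec-5-ene-2,15-dione
Product: 7 2-(2-bromoethyl)-5,5-dimethyl-2-[(9E)-12-(2,5,5-trimethyl-1,3-dioxan-2-yl)dodec-9-en-1-yl]-1,3-dioxane
Conditions: 2,2-dimethylpropane-1,3-diol (3 equiv), HC(OEt)3 (2.2 equiv), TsOH·H2O (5 mol %), CH2Cl2, rt
Reagents that add atoms: 2,2-dimethylpropane-1,3-diol OCC(C)(C)CO
Why: Acid-catalysed ketalisation with an orthoformate as water scavenger should protect both ketones at room temperature without loss of HBr, and the 5,5-dimethyl-1,3-dioxane next to the bromide gives a β-ketal bromide whose Grignard reagent is stable; no stereocenter is formed.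

**Step 4**
Reactants: 8 methyl D-alaninate hydrochloride
Product: 9 methyl (2R)-2-[(diphenylmethylidene)amino]propanoate
Conditions: Ph2C=NH (1 equiv), CH2Cl2, rt
Reagents that add atoms: benzophenone imine N=C(c1ccccc1)c1ccccc1
Why: Transimination of the amino ester hydrochloride with benzophenone imine is driven by precipitation of NH4Cl and needs no base, so the D-alanine stereocenter should be kept.

**Step 5**
Reactants: 7 2-(2-bromoethyl)-5,5-dimethyl-2-[(9E)-12-(2,5,5-trimethyl-1,3-dioxan-2-yl)dodec-9-en-1-yl]-1,3-dioxane; 9 methyl (2R)-2-[(diphenylmethylidene)amino]propanoate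
Product: 14 (2R,3R)-2-methyl-6-[(9E)-13-oxotetradec-9-en-1-yl]-2,3,4,5-tetrahydropyridin-3-ol, via Grignard reagent 10 (not isolated), via aluminium hemiacetal 11 (not isolated), via syn imino alcohol 12 (not isolated), via amino diketone 13 (not isolated)
Conditions: 9, iBu2AlH (1.05 equiv), CH2Cl2, −78 °C; then 10 (2 equiv; from 7, Mg, THF, 25 °C), −78 °C to rt; then 2 M aq HCl, THF, 40 °C; then NaHCO3 to pH 9
Reagents that add atoms: water O
Why: iBu2AlH should stop at aluminium hemiacetal 11, which on addition of 10 collapses to an aldehyde held in a five-membered chelate (carbonyl oxygen, metal, imine nitrogen), so that the β-ketal Grignard reagent, a ketone homoenolate in which the carbon β to the masked C6 carbonyl reacts as a nucleophile, forms the C3–C4 bond; aqueous acid then cleaves the benzophenone imine and both ketals, and on neutralisation the free amine condenses with the C6 ketone to form the N1–C6 bond. The closest known reaction types are the one-pot reductive alkylation of amino ester benzophenone imines with Grignard reagents to threo amino alcohols, homoaldol additions of β-ketal Grignard reagents, and the spontaneous cyclocondensation of δ-amino ketones to 2,3,4,5-tetrahydropyridines. The piperidine ring closes by 6-exo-trig attack of nitrogen on the C6 carbonyl followed by loss of water. The new stereocenter C3 is controlled by the D-alanine-derived C2 under Cram chelate control: the nucleophile approaches the chelated aldehyde from the face opposite the C2 methyl group, which should give the syn (2R,3R) amino alcohol. The step needs syn over anti selectivity at C3, retention at C2 and C=N formation at C6 in preference to the remote methyl ketone; these are secured by the chelating imine nitrogen, by never liberating a free α-amino aldehyde, and by the 1,5-relationship of nitrogen and C6, which makes only that condensation intramolecular. Hydroxy imine, lactol and bicyclic N,O-acetal forms of 14 are in equilibrium and converge in step 6.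

**Step 6**
Reactants: 14 (2R,3R)-2-methyl-6-[(9E)-13-oxotetradec-9-en-1-yl]-2,3,4,5-tetrahydropyridin-3-ol
Product: 15 (2R,3R,6S)-2-methyl-6-(13-oxotetradecyl)piperidin-3-ol, (−)-spectaline
Conditions: H2 (1 atm), 10% Pd/C, EtOH, rt
Reagents that add atoms: none
Why: Heterogeneous catalytic hydrogenation should saturate the side-chain alkene and add hydrogen to the cyclic C=N bond from the face opposite the cis 2-methyl and 3-hydroxy groups, placing the C6 chain cis to both (6S), while the methyl ketone is not reduced over Pd/C at 1 atm.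

**Step 7**
Reactants: 15 (2R,3R,6S)-2-methyl-6-(13-oxotetradecyl)piperidin-3-ol
Product: 16 (2R,3R,6S)-2-methyl-6-(13-oxotetradecyl)piperidin-3-yl acetate, (−)-3-O-acetylspectaline
Conditions: AcCl (3 equiv), CF3CO2H, 0 °C to rt; evaporate; cold aq NaHCO3, CH2Cl2
Reagents that add atoms: acetyl chloride CC(=O)Cl
Why: Chemoselective O-acylation of an amino alcohol in strong acid: the piperidine nitrogen is fully protonated and cannot be acylated, so only the secondary alcohol should be esterified, with no change at any stereocenter.

**Compound list**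
1 | 10-bromodec-1-ene | C=CCCCCCCCCBr | starting material
2 | 3-bromopropanoyl chloride | O=C(Cl)CCBr | starting material
3 | dec-9-enylmagnesium bromide | C=CCCCCCCCC[Mg]Br | intermediate
4 | 1-bromotridec-12-en-3-one | BrCCC(=O)CCCCCCCCC=C | intermediate
5 | hex-5-en-2-one | CC(=O)CCC=C | starting material
6 | (5E)-17-bromoheptadec-5-ene-2,15-dione | CC(=O)CC/C=C/CCCCCCCCC(=O)CCBr | intermediate
7 | 2-(2-bromoethyl)-5,5-dimethyl-2-[(9E)-12-(2,5,5-trimethyl-1,3-dioxan-2-yl)dodec-9-en-1-yl]-1,3-dioxane | BrCCC1(OCC(C)(C)CO1)CCCCCCCC/C=C/CCC1(C)OCC(C)(C)CO1 | intermediate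
8 | methyl D-alaninate hydrochloride | C[C@@H](N)C(=O)OC.Cl | starting material
9 | methyl (2R)-2-[(diphenylmethylidene)amino]propanoate | C[C@@H](N=C(c1ccccc1)c1ccccc1)C(=O)OC | intermediate
10 | Grignard reagent of 7, {2-[5,5-dimethyl-2-[(9E)-12-(2,5,5-trimethyl-1,3-dioxan-2-yl)dodec-9-en-1-yl]-1,3-dioxan-2-yl]ethyl}magnesium bromide | Br[Mg]CCC1(OCC(C)(C)CO1)CCCCCCCC/C=C/CCC1(C)OCC(C)(C)CO1 | intermediate
11 | aluminium hemiacetal, [(2R)-2-[(diphenylmethylidene)amino]-1-methoxypropoxy]bis(2-methylpropyl)aluminium | C[C@@H](N=C(c1ccccc1)c1ccccc1)C(OC)O[Al](CC(C)C)CC(C)C | intermediate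
12 | syn imino alcohol, (2R,3R)-5-{5,5-dimethyl-2-[(9E)-12-(2,5,5-trimethyl-1,3-dioxan-2-yl)dodec-9-en-1-yl]-1,3-dioxan-2-yl}-2-[(diphenylmethylidene)amino]pentan-3-ol | C[C@@H](N=C(c1ccccc1)c1ccccc1)[C@H](O)CCC1(OCC(C)(C)CO1)CCCCCCCC/C=C/CCC1(C)OCC(C)(C)CO1 | intermediate
13 | amino diketone, (5E,18R,19R)-19-amino-18-hydroxyicos-5-ene-2,15-dione | C[C@@H](N)[C@H](O)CCC(=O)CCCCCCCC/C=C/CCC(C)=O | intermediate
14 | (2R,3R)-2-methyl-6-[(9E)-13-oxotetradec-9-en-1-yl]-2,3,4,5-tetrahydropyridin-3-ol | CC(=O)CC/C=C/CCCCCCCCC1=N[C@H](C)[C@H](O)CC1 | intermediate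
15 | (2R,3R,6S)-2-methyl-6-(13-oxotetradecyl)piperidin-3-ol, (−)-spectaline | CC(=O)CCCCCCCCCCCC[C@H]1CC[C@@H](O)[C@@H](C)N1 | intermediate
16 | (2R,3R,6S)-2-methyl-6-(13-oxotetradecyl)piperidin-3-yl acetate, (−)-3-O-acetylspectaline | CC(=O)CCCCCCCCCCCC[C@H]1CC[C@@H](OC(C)=O)[C@@H](C)N1 | target

**Step count and risks**
Total steps: 7. Longest linear sequence: 6 (steps 1, 2, 3, 5, 6, 7, from 10-bromodec-1-ene).

Steps most likely to fail:

1. Step 5. The risk is loss of chelation control so that the anti diastereomer forms, sluggish addition of the bulky functionalised Grignard reagent to the aluminium hemiacetal, or over-reduction of the ester. The fallback sets C3 by ketone reduction instead of aldehyde addition; it sets out from 8 (and 7) and returns at 15. N,N-Dibenzylation of 8 (BnBr, K2CO3, MeCN, 60 °C) should give methyl (2R)-2-(dibenzylamino)propanoate F1. MeNHOMe·HCl and iPrMgCl (THF, −20 °C) should convert it into the Weinreb amide (2R)-2-(dibenzylamino)-N-methoxy-N-methylpropanamide F2. Grignard reagent 10, made from 7 as in step 5, should add once to give the α-(dibenzylamino) ketone F3. NaBH4 (MeOH, −20 °C) should reduce it under Felkin–Anh, non-chelation control to the syn (2R,3R)-dibenzylamino alcohol F4. Hydrogenation over Pd(OH)2/C in MeOH containing aqueous HCl should remove both benzyl groups, saturate the alkene and cleave both ketals; the saturated cyclic imine (2R,3R)-2-methyl-6-(13-oxotetradecyl)-2,3,4,5-tetrahydropyridin-3-ol F5 that then forms should be reduced in the same flask, giving 15 after basification.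

2. Step 1. The risk is loss of HBr from the acid chloride or from the product, giving a vinyl ketone that consumes Grignard reagent by conjugate addition, or a second addition to the ketone. The fallback builds the β-bromo ketone from an enone; it sets out from 1 and returns at 4. Grignard reagent 3, made from 1, should add to acrolein (THF, −78 °C) to give trideca-1,12-dien-3-ol F6. MnO2 (CH2Cl2, rt) should oxidise it to trideca-1,12-dien-3-one F7. Conjugate addition of Me3SiBr (CH2Cl2, −40 °C) should give the silyl enol ether [(1-bromotrideca-2,12-dien-3-yl)oxy](trimethyl)silane F8, which is hydrolysed to 4 on aqueous work-up.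

3. Step 7. The risk is transfer of the acetyl group to nitrogen, by direct N-acylation on incomplete protonation or by O-to-N migration when the free base is liberated. The fallback acetylates before the amine exists; it sets out from 14 and returns at 16. Ac2O, pyridine and catalytic DMAP (CH2Cl2, 0 °C) should esterify the alcohol of 14, whose imine nitrogen carries no hydrogen, to give (2R,3R)-2-methyl-6-[(9E)-13-oxotetradec-9-en-1-yl]-2,3,4,5-tetrahydropyridin-3-yl acetate F9. Hydrogenation (H2, Pd/C, EtOAc) should then give 16 directly under neutral conditions.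

**Further compounds**
F1 | step 5 | methyl (2R)-2-(dibenzylamino)propanoate | C[C@@H](N(Cc1ccccc1)Cc1ccccc1)C(=O)OC
F2 | step 5 | (2R)-2-(dibenzylamino)-N-methoxy-N-methylpropanamide | C[C@@H](N(Cc1ccccc1)Cc1ccccc1)C(=O)N(C)OC
F3 | step 5 | (2R)-2-(dibenzylamino)-5-{5,5-dimethyl-2-[(9E)-12-(2,5,5-trimethyl-1,3-dioxan-2-yl)dodec-9-en-1-yl]-1,3-dioxan-2-yl}pentan-3-one | C[C@@H](N(Cc1ccccc1)Cc1ccccc1)C(=O)CCC1(OCC(C)(C)CO1)CCCCCCCC/C=C/CCC1(C)OCC(C)(C)CO1
F4 | step 5 | (2R,3R)-2-(dibenzylamino)-5-{5,5-dimethyl-2-[(9E)-12-(2,5,5-trimethyl-1,3-dioxan-2-yl)dodec-9-en-1-yl]-1,3-dioxan-2-yl}pentan-3-ol | C[C@@H](N(Cc1ccccc1)Cc1ccccc1)[C@H](O)CCC1(OCC(C)(C)CO1)CCCCCCCC/C=C/CCC1(C)OCC(C)(C)CO1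
F5 | step 5 | (2R,3R)-2-methyl-6-(13-oxotetradecyl)-2,3,4,5-tetrahydropyridin-3-ol | CC(=O)CCCCCCCCCCCCC1=N[C@H](C)[C@H](O)CC1
F6 | step 1 | trideca-1,12-dien-3-ol | C=CC(O)CCCCCCCCC=C
F7 | step 1 | trideca-1,12-dien-3-one | C=CC(=O)CCCCCCCCC=C
F8 | step 1 | [(1-bromotrideca-2,12-dien-3-yl)oxy](trimethyl)silane | BrCC=C(O[Si](C)(C)C)CCCCCCCCC=C
F9 | step 7 | (2R,3R)-2-methyl-6-[(9E)-13-oxotetradec-9-en-1-yl]-2,3,4,5-tetrahydropyridin-3-yl acetate | CC(=O)CC/C=C/CCCCCCCCC1=N[C@H](C)[C@H](OC(C)=O)CC1
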